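**Plan**

- Numbering (carotenoid): ring A is C1–C6 (C3=O, C4=C5) with the exocyclic C6=C7 bond; C8 is the chain ketone; ring B is C1'–C6' (C3'-OH), joined to the chain through C7'≡C8'.
- Retrosynthetic cuts, in order: C7–C8 (alkenyl–acyl bond; fragment 1 = C10 ring A alkenylboronic acid, fragment 2 = C30 thioester), then C11=C12, C11'=C12', C6'–C7', and last C6=C7 of ring A.
- Enabling feature: C8 is a ketone flanked only by sp2 carbons (C7 of the ring A ylidene and C9). A neutral thioester/alkenylboron coupling under Pd/Cu can therefore form C7–C8 at the final oxidation level, as the last step, with the C3 enone and the 3'-OH unprotected.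
- Forward: ketoisophorone → ring A (Z)-alkenylboronic acid (3 steps); actinol → ring B triflate → C15 phosphonium salt → C25 aldehyde → C30 ester → thioester → union. Both rings are bought; none is built.
- Stereochemistry: C3' (R) comes from (4R,6R)-actinol. The 6Z geometry comes from the syn B–O elimination of the boron–Wittig step and is retained in the coupling. The chain E-alkenes come from the (E)-enynol, the all-E C10 dialdehyde and E-selective olefinations.

Key step: step 14

Assumption: (4R,6R)-actinol 12, the all-E C10 dialdehyde 19 and bis(pinacolato)borylmethane 3 are purchased; all polyene work is done in the dark under argon.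

**Route**

Step 1
Reactants: 1 ketoisophorone (2,6,6-trimethylcyclohex-2-ene-1,4-dione)
Product: 2 7,9,9-trimethyl-1,4-dioxaspiro[4.5]dec-6-en-8-one
Conditions: ethylene glycol (1.2 equiv), p-TsOH (cat.), benzene, reflux, Dean–Stark
Reagents that add atoms: ethylene glycol, OCCO
Why: Acid-catalysed ketalisation with azeotropic removal of water; the C4 carbonyl (flanked by CH and CH2) reacts, while the C1 carbonyl, shielded by the gem-dimethyl carbon and the 2-methyl group, should not; no stereocentre is formed.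

Step 2
Reactants: 2 7,9,9-trimethyl-1,4-dioxaspiro[4.5]dec-6-en-8-one; 3 bis(pinacolato)borylmethane
Product: 6 (Z)-2-[(7,9,9-trimethyl-1,4-dioxaspiro[4.5]dec-6-en-8-ylidene)methyl]-4,4,5,5-tetramethyl-1,3,2-dioxaborolane, via lithiated diborylmethane 4 (not isolated), via lithium alkoxide adduct 5 (not isolated)
Conditions: lithium 2,2,6,6-tetramethylpiperidide (1.2 equiv), 3 (1.3 equiv), THF, 0 °C; then 2, −78 °C to rt
Reagents that add atoms: none
Why: Boron–Wittig olefination: the lithiated geminal diboronate adds 1,2 to the ketone (no α-hydrogen; the β-carbon is shielded by the neighbouring ketal carbon) and the alkoxide expels one boryl group by syn B–O elimination, the surviving boryl group settling anti to the bulkier quaternary C(CH3)2 flank, which should give the Z alkene; any E isomer is to be removed by chromatography.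

Step 3
Reactants: 6 (Z)-alkenyl pinacol boronate ketal
Product: 7 [(Z)-(2,6,6-trimethyl-4-oxocyclohex-2-en-1-ylidene)methyl]boronic acid
Conditions: MeB(OH)2 (10 equiv), 0.1 M aq. HCl/acetone (1:1), rt; evaporate
Reagents that add atoms: water, O; methylboronic acid, CB(O)O
Why: Acid-catalysed transesterification of the pinacol ester onto volatile methylboronic acid runs alongside hydrolysis of the dioxolane to the conjugated enone; neither event acts on the exocyclic C=C, so the Z geometry should be kept.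

Step 4
Reactants: 8 ethyl 2-(triphenylphosphoranylidene)propanoate; 9 chloroacetaldehyde
Product: 10 ethyl (2E)-4-chloro-2-methylbut-2-enoate
Conditions: 9 (50% in water, 1.5 equiv), CH2Cl2, 0 °C to rt
Reagents that add atoms: none
Why: Wittig olefination with an ester-stabilised ylide, which tolerates water and is E-selective for the trisubstituted enoate.

Step 5
Reactants: 10 ethyl (2E)-4-chloro-2-methylbut-2-enoate
Product: 11 ethyl (2E)-4-(diethoxyphosphoryl)-2-methylbut-2-enoate
Conditions: P(OEt)3 (1.5 equiv), neat, 140 °C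
Reagents that add atoms: triethyl phosphite, CCOP(OCC)OCC
Why: Michaelis–Arbuzov reaction of the primary allylic chloride, chloroethane distilling off; the conjugated E alkene is not involved.

Step 6
Reactants: 12 (4R,6R)-4-hydroxy-2,2,6-trimethylcyclohexan-1-one (actinol)
Product: 13 (4R,6R)-2,2,6-trimethyl-4-(triethylsilyloxy)cyclohexan-1-one
Conditions: Et3SiCl, imidazole, DMF, 0 °C to rt
Reagents that add atoms: chlorotriethylsilane, CC[Si](Cl)(CC)CC
Why: Standard silylation of the secondary alcohol; both stereocentres are untouched.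

Step 7
Reactants: 13 (4R,6R)-2,2,6-trimethyl-4-(triethylsilyloxy)cyclohexan-1-one
Product: 15 (4R)-2,6,6-trimethyl-4-(triethylsilyloxy)cyclohex-1-en-1-yl trifluoromethanesulfonate, via lithium enolate 14 (not isolated)
Conditions: LiN(i-Pr)2, THF, −78 °C; then PhNTf2, −78 to 0 °C
Reagents that add atoms: N-phenylbis(trifluoromethanesulfonimide), FC(F)(F)S(=O)(=O)N(c1ccccc1)S(=O)(=O)C(F)(F)F
Why: Enolate O-triflation: the ketone can enolise only toward C6 because C2 is quaternary, so a single tetrasubstituted enol triflate should form; the C6 stereocentre is erased and C4 (R) is untouched.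

Step 8
Reactants: 15 ring B enol triflate; 16 (2E)-3-methylpent-2-en-4-yn-1-ol
Product: 17 (2E)-3-methyl-5-[(4R)-2,6,6-trimethyl-4-(triethylsilyloxy)cyclohex-1-en-1-yl]pent-2-en-4-yn-1-ol
Conditions: Pd(PPh3)4 (5 mol %), CuI (10 mol %), i-Pr2NH, THF, rt
Reagents that add atoms: none
Why: Sonogashira coupling of the alkenyl triflate with the terminal alkyne; the E geometry of the enynol and the C4 stereocentre are carried through unchanged.

Step 9
Reactants: 17 C15 silyloxy enynol
Product: 18 {(2E)-5-[(4R)-4-hydroxy-2,6,6-trimethylcyclohex-1-en-1-yl]-3-methylpent-2-en-4-yn-1-yl}triphenylphosphonium bromide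
Conditions: PPh3·HBr (1.2 equiv), MeOH, rt, dark
Reagents that add atoms: triphenylphosphine hydrobromide, Br.c1ccc(cc1)P(c1ccccc1)c1ccccc1
Why: Protonation of the allylic alcohol and capture of the allylic cation at its primary terminus by PPh3 gives the phosphonium salt, while the acidic methanol removes the triethylsilyl group; the less hindered E enyne geometry should persist.

Step 10
Reactants: 18 C15 hydroxy phosphonium bromide; 19 (2E,4E,6E)-2,7-dimethylocta-2,4,6-trienedial
Product: 22 (2E,4E,6E,8E,10E)-13-[(4R)-4-hydroxy-2,6,6-trimethylcyclohex-1-en-1-yl]-2,7,11-trimethyltrideca-2,4,6,8,10-pentaen-12-ynal, via phosphorus ylide 20 (not isolated), via 8Z isomer 21 (not isolated)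
Conditions: 19 (3 equiv), NaOMe (1.1 equiv, slow addition), CH2Cl2/MeOH, −10 °C to rt; work-up; then PdCl2(MeCN)2 (2 mol %), Et3N, CH2Cl2, rt, dark
Reagents that add atoms: none
Why: Wittig reaction of the semi-stabilised allylic ylide with an excess of the symmetrical dialdehyde should stop at mono-olefination; the new disubstituted C8=C9 bond forms as an E/Z mixture, and the hindered Z isomer is converted into E by PdCl2(MeCN)2-catalysed isomerisation.

Step 11
Reactants: 22 C25 hydroxy aldehyde; 11 ethyl (2E)-4-(diethoxyphosphoryl)-2-methylbut-2-enoate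
Product: 24 ethyl (2E,4E,6E,8E,10E,12E,14E)-17-[(4R)-4-hydroxy-2,6,6-trimethylcyclohex-1-en-1-yl]-2,6,11,15-tetramethylheptadeca-2,4,6,8,10,12,14-heptaen-16-ynoate, via sodium phosphonate anion 23 (not isolated)
Conditions: 11 (1.4 equiv), NaH (1.3 equiv), THF, 0 °C; then 22, 0 °C to rt
Reagents that add atoms: none
Why: Horner–Wadsworth–Emmons olefination with the vinylogous phosphonate anion, which reacts at its phosphorus-bearing carbon and should give the new disubstituted alkene E; the free hydroxyl is not deprotonated by the stabilised anion.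

Step 12
Reactants: 24 C30 ethyl ester
Product: 26 (2E,4E,6E,8E,10E,12E,14E)-17-[(4R)-4-hydroxy-2,6,6-trimethylcyclohex-1-en-1-yl]-2,6,11,15-tetramethylheptadeca-2,4,6,8,10,12,14-heptaen-16-ynoic acid, via potassium carboxylate 25 (not isolated)
Conditions: KOH (5 equiv), EtOH/THF/H2O, 45 °C, dark; then 1 M aq. HCl to pH 4, 0 °C
Reagents that add atoms: potassium hydroxide, [K+].[OH-]
Why: Saponification of the ethyl ester followed by mild acidification; no other group is base-labile and no stereo-element is affected.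

Step 13
Reactants: 26 C30 hydroxy acid
Product: 27 S-(4-methylphenyl) (2E,4E,6E,8E,10E,12E,14E)-17-[(4R)-4-hydroxy-2,6,6-trimethylcyclohex-1-en-1-yl]-2,6,11,15-tetramethylheptadeca-2,4,6,8,10,12,14-heptaen-16-ynethioate
Conditions: 4-methylbenzenethiol (1.1 equiv), DCC (1.1 equiv), DMAP (5 mol %), CH2Cl2, 0 °C to rt, dark
Reagents that add atoms: 4-methylbenzenethiol, Cc1ccc(S)cc1
Why: Steglich-type thioesterification: the carbodiimide-activated acid should be captured by the arenethiol far faster than by the hindered secondary hydroxyl, and the low temperature should suppress conjugate addition of the thiol.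

Step 14
Reactants: 27 C30 S-(4-methylphenyl) thioester; 7 ring A (Z)-alkenylboronic acid
Product: 28 CNP0205386.1, (4Z)-4-[(3E,5E,7E,9E,11E,13E,15E)-18-[(4R)-4-hydroxy-2,6,6-trimethylcyclohex-1-en-1-yl]-3,7,12,16-tetramethyl-2-oxooctadeca-3,5,7,9,11,13,15-heptaen-17-yn-1-ylidene]-3,5,5-trimethylcyclohex-2-en-1-one
Conditions: 7 (1.5 equiv), Pd2(dba)3 (2.5 mol %), P(2-furyl)3 (15 mol %), Cu(O2CC4H3S) (copper thiophene-2-carboxylate, 1.6 equiv), THF, 45 °C, argon, dark
Reagents that add atoms: none
Why: Liebeskind–Srogl coupling: zerovalent palladium inserts into the C(acyl)–S bond of 27 (the sulfur being held by copper), the copper carboxylate activates the B(OH)2 group of 7 and takes up the thiolate while the alkenyl group passes from boron to palladium, and reductive elimination forms the C7–C8 bond at the ketone oxidation level. The closest known reaction type is the ketone synthesis from a thioester and an alkenylboronic acid under Pd catalysis with a stoichiometric copper carboxylate. No ring is closed and no stereocentre is formed; the C3' centre is remote and untouched. The 6Z geometry should be carried over from 7 because transmetalation and reductive elimination at an alkenyl carbon proceed with retention, and with the acyl group beside trigonal C5 instead of quaternary C1 this isomer should also be the less strained one. The step needs chemoselectivity for the thioester over the C3 enone, the C7'≡C8' alkyne, the polyene and the free 3'-OH, which the base-free neutral conditions should secure; C8 has no sp3 α-hydrogen and alkenoyl–palladium species lose CO only slowly, so neither enolisation nor decarbonylation should compete.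

**Compound list**

1 | ketoisophorone (2,6,6-trimethylcyclohex-2-ene-1,4-dione) | CC1=CC(=O)CC(C)(C)C1=O | starting material
2 | 7,9,9-trimethyl-1,4-dioxaspiro[4.5]dec-6-en-8-one | CC1=CC2(OCCO2)CC(C)(C)C1=O | intermediate
3 | bis(pinacolato)borylmethane, 2,2'-methylenebis(4,4,5,5-tetramethyl-1,3,2-dioxaborolane) | CC1(C)OB(CB2OC(C)(C)C(C)(C)O2)OC1(C)C | starting material
4 | [bis(4,4,5,5-tetramethyl-1,3,2-dioxaborolan-2-yl)methyl]lithium (formed in the flask) | [Li]C(B1OC(C)(C)C(C)(C)O1)B1OC(C)(C)C(C)(C)O1 | intermediate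
5 | lithium 8-[bis(4,4,5,5-tetramethyl-1,3,2-dioxaborolan-2-yl)methyl]-7,9,9-trimethyl-1,4-dioxaspiro[4.5]dec-6-en-8-olate (racemic; formed in the flask) | [Li]OC1(C(B2OC(C)(C)C(C)(C)O2)B3OC(C)(C)C(C)(C)O3)C(C)=CC4(OCCO4)CC1(C)C | intermediate
6 | (Z)-2-[(7,9,9-trimethyl-1,4-dioxaspiro[4.5]dec-6-en-8-ylidene)methyl]-4,4,5,5-tetramethyl-1,3,2-dioxaborolane | CC1=CC2(OCCO2)CC(C)(C)/C1=C/B3OC(C)(C)C(C)(C)O3 | intermediate
7 | [(Z)-(2,6,6-trimethyl-4-oxocyclohex-2-en-1-ylidene)methyl]boronic acid | CC1=CC(=O)CC(C)(C)/C1=C/B(O)O | intermediate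
8 | ethyl 2-(triphenylphosphoranylidene)propanoate | CCOC(=O)C(C)=P(c1ccccc1)(c1ccccc1)c1ccccc1 | starting material
9 | chloroacetaldehyde (50% aqueous solution) | ClCC=O | starting material
10 | ethyl (2E)-4-chloro-2-methylbut-2-enoate | CCOC(=O)/C(C)=C/CCl | intermediate
11 | ethyl (2E)-4-(diethoxyphosphoryl)-2-methylbut-2-enoate | CCOC(=O)/C(C)=C/CP(=O)(OCC)OCC | intermediate
12 | (4R,6R)-4-hydroxy-2,2,6-trimethylcyclohexan-1-one (actinol) | O=C1[C@H](C)C[C@@H](O)CC1(C)C | starting material
13 | (4R,6R)-2,2,6-trimethyl-4-(triethylsilyloxy)cyclohexan-1-one | O=C1[C@H](C)C[C@@H](O[Si](CC)(CC)CC)CC1(C)C | intermediate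
14 | lithium (4R)-2,6,6-trimethyl-4-(triethylsilyloxy)cyclohex-1-en-1-olate (formed in the flask) | [Li]OC1=C(C)C[C@@H](O[Si](CC)(CC)CC)CC1(C)C | intermediate
15 | (4R)-2,6,6-trimethyl-4-(triethylsilyloxy)cyclohex-1-en-1-yl trifluoromethanesulfonate | FC(F)(F)S(=O)(=O)OC1=C(C)C[C@@H](O[Si](CC)(CC)CC)CC1(C)C | intermediate
16 | (2E)-3-methylpent-2-en-4-yn-1-ol | C#C/C(C)=C/CO | starting material
17 | (2E)-3-methyl-5-[(4R)-2,6,6-trimethyl-4-(triethylsilyloxy)cyclohex-1-en-1-yl]pent-2-en-4-yn-1-ol | OC/C=C(\C)C#CC1=C(C)C[C@@H](O[Si](CC)(CC)CC)CC1(C)C | intermediate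
18 | {(2E)-5-[(4R)-4-hydroxy-2,6,6-trimethylcyclohex-1-en-1-yl]-3-methylpent-2-en-4-yn-1-yl}triphenylphosphonium bromide | [Br-].c1ccc(cc1)[P+](c1ccccc1)(c1ccccc1)C/C=C(\C)C#CC1=C(C)C[C@@H](O)CC1(C)C | intermediate
19 | (2E,4E,6E)-2,7-dimethylocta-2,4,6-trienedial | O=C/C(C)=C/C=C/C=C(\C)C=O | starting material
20 | {(2E)-5-[(4R)-4-hydroxy-2,6,6-trimethylcyclohex-1-en-1-yl]-3-methylpent-2-en-4-yn-1-ylidene}triphenylphosphorane (ylide of 18; formed in the flask) | c1ccc(cc1)P(c1ccccc1)(c1ccccc1)=C/C=C(\C)C#CC1=C(C)C[C@@H](O)CC1(C)C | intermediate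
21 | (2E,4E,6E,8Z,10E)-13-[(4R)-4-hydroxy-2,6,6-trimethylcyclohex-1-en-1-yl]-2,7,11-trimethyltrideca-2,4,6,8,10-pentaen-12-ynal (8Z isomer of 22; formed in the flask) | O=C/C(C)=C/C=C/C=C(C)/C=C\C=C(/C)C#CC1=C(C)C[C@@H](O)CC1(C)C | intermediate
22 | (2E,4E,6E,8E,10E)-13-[(4R)-4-hydroxy-2,6,6-trimethylcyclohex-1-en-1-yl]-2,7,11-trimethyltrideca-2,4,6,8,10-pentaen-12-ynal | O=C/C(C)=C/C=C/C=C(C)/C=C/C=C(\C)C#CC1=C(C)C[C@@H](O)CC1(C)C | intermediate
23 | sodium salt of the C4 carbanion of 11 (formed in the flask) | [Na+].CCOC(=O)/C(C)=C/[CH-]P(=O)(OCC)OCC | intermediate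
24 | ethyl (2E,4E,6E,8E,10E,12E,14E)-17-[(4R)-4-hydroxy-2,6,6-trimethylcyclohex-1-en-1-yl]-2,6,11,15-tetramethylheptadeca-2,4,6,8,10,12,14-heptaen-16-ynoate | CCOC(=O)/C(C)=C/C=C/C(C)=C/C=C/C=C(C)/C=C/C=C(\C)C#CC1=C(C)C[C@@H](O)CC1(C)C | intermediate
25 | potassium salt of 26 (formed in the flask) | [K+].[O-]C(=O)/C(C)=C/C=C/C(C)=C/C=C/C=C(C)/C=C/C=C(\C)C#CC1=C(C)C[C@@H](O)CC1(C)C | intermediate
26 | (2E,4E,6E,8E,10E,12E,14E)-17-[(4R)-4-hydroxy-2,6,6-trimethylcyclohex-1-en-1-yl]-2,6,11,15-tetramethylheptadeca-2,4,6,8,10,12,14-heptaen-16-ynoic acid | OC(=O)/C(C)=C/C=C/C(C)=C/C=C/C=C(C)/C=C/C=C(\C)C#CC1=C(C)C[C@@H](O)CC1(C)C | intermediate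
27 | S-(4-methylphenyl) (2E,4E,6E,8E,10E,12E,14E)-17-[(4R)-4-hydroxy-2,6,6-trimethylcyclohex-1-en-1-yl]-2,6,11,15-tetramethylheptadeca-2,4,6,8,10,12,14-heptaen-16-ynethioate | Cc1ccc(cc1)SC(=O)/C(C)=C/C=C/C(C)=C/C=C/C=C(C)/C=C/C=C(\C)C#CC1=C(C)C[C@@H](O)CC1(C)C | intermediate
28 | CNP0205386.1, (4Z)-4-[(3E,5E,7E,9E,11E,13E,15E)-18-[(4R)-4-hydroxy-2,6,6-trimethylcyclohex-1-en-1-yl]-3,7,12,16-tetramethyl-2-oxooctadeca-3,5,7,9,11,13,15-heptaen-17-yn-1-ylidene]-3,5,5-trimethylcyclohex-2-en-1-one | CC1=CC(=O)CC(C)(C)/C1=C/C(=O)/C(C)=C/C=C/C(C)=C/C=C/C=C(C)/C=C/C=C(\C)C#CC1=C(C)C[C@@H](O)CC1(C)C | target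

**Step count and risks**

Total step count: 14. Longest linear sequence: 9 steps (steps 6 to 14, from 12).

Steps most likely to fail:

Step 2 (boron–Wittig olefination). What may go wrong: the bulky diborylmethyl anion may fail to add to the hindered carbonyl or may add in conjugate fashion, and the B–O elimination may discriminate poorly between the two flanks. Fallback (enolate triflation and borylation in place of carbonyl olefination): starting from 2, methylene transfer from dimethylsulfonium methylide (Me3SI, n-BuLi, THF, −10 °C; Corey–Chaykovsky) would give the racemic spiro-epoxide F1. Lewis-acid rearrangement (BF3·OEt2, CH2Cl2, −78 °C; Meinwald) would give the ring aldehyde F2. Enolisation with KN(SiMe3)2 and O-triflation with PhNTf2 would give the (Z)-enol triflate F3, the geometric isomers being separable. Miyaura borylation (B2pin2, PdCl2(PPh3)2, PPh3, KOPh, toluene, 50 °C), which keeps the alkene geometry, would rejoin the route at 6.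

Step 14 (thioester/boronic acid coupling). What may go wrong: slow boron-to-palladium transfer of the hindered, electron-poor alkenyl group, so that protodeboronation and thioester decomposition win, or partial loss of the 6Z geometry at the alkenylpalladium stage. Fallback (carbonyl addition and oxidation in place of acyl cross-coupling): starting from 7, iododeboronation with N-iodosuccinimide (MeCN, 0 °C; retention) would give the (Z)-alkenyl iodide F4. Starting from 24, reduction with i-Bu2AlH (CH2Cl2, −78 °C) would give the C30 allylic diol F5, and MnO2 (CH2Cl2, rt) the C30 aldehyde F6. Nozaki–Hiyama–Kishi coupling of F4 with F6 (CrCl2, NiCl2 cat., DMSO/THF, rt) would give the C8 carbinol F7 as a mixture of epimers. MnO2, which oxidises only the doubly allylic hydroxyl, would rejoin the route at 28.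

Step 13 (thioesterification). What may go wrong: conjugate addition of the arenethiol along the polyenoyl chain, and acylation of the free 3'-hydroxyl by the activated acid with oligomer formation. Fallback (thioester carried in by the olefination reagent in place of late acyl activation): starting from 11, selective saponification of the carboxylic ester (LiOH, THF/H2O, rt) would give the phosphonate acid F8, and DCC/DMAP with 4-methylbenzenethiol the thioester phosphonate F9. Horner–Wadsworth–Emmons reaction of F9 with aldehyde 22 under mild conditions (LiCl, 1,8-diazabicyclo[5.4.0]undec-7-ene, MeCN, rt) would rejoin the route at 27.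

Further compounds
F1 | step 2 | racemic spiro-epoxide of 2 (oxirane spiro-fused at C8 of the 7,9,9-trimethyl-1,4-dioxaspiro[4.5]dec-6-ene ring) | CC1=CC2(OCCO2)CC(C)(C)C13CO3
F2 | step 2 | racemic 7,9,9-trimethyl-1,4-dioxaspiro[4.5]dec-6-ene-8-carbaldehyde | CC1=CC2(OCCO2)CC(C)(C)C1C=O
F3 | step 2 | (Z)-(7,9,9-trimethyl-1,4-dioxaspiro[4.5]dec-6-en-8-ylidene)methyl trifluoromethanesulfonate | CC1=CC2(OCCO2)CC(C)(C)/C1=C/OS(=O)(=O)C(F)(F)F
F4 | step 14 | (4Z)-4-(iodomethylidene)-3,5,5-trimethylcyclohex-2-en-1-one | CC1=CC(=O)CC(C)(C)/C1=C/I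
F5 | step 14 | (2E,4E,6E,8E,10E,12E,14E)-17-[(4R)-4-hydroxy-2,6,6-trimethylcyclohex-1-en-1-yl]-2,6,11,15-tetramethylheptadeca-2,4,6,8,10,12,14-heptaen-16-yn-1-ol | OC/C(C)=C/C=C/C(C)=C/C=C/C=C(C)/C=C/C=C(\C)C#CC1=C(C)C[C@@H](O)CC1(C)C
F6 | step 14 | (2E,4E,6E,8E,10E,12E,14E)-17-[(4R)-4-hydroxy-2,6,6-trimethylcyclohex-1-en-1-yl]-2,6,11,15-tetramethylheptadeca-2,4,6,8,10,12,14-heptaen-16-ynal | O=C/C(C)=C/C=C/C(C)=C/C=C/C=C(C)/C=C/C=C(\C)C#CC1=C(C)C[C@@H](O)CC1(C)C
F7 | step 14 | C8 carbinol of 28 (both C8 epimers), (4Z)-4-[(3E,5E,7E,9E,11E,13E,15E)-2-hydroxy-18-[(4R)-4-hydroxy-2,6,6-trimethylcyclohex-1-en-1-yl]-3,7,12,16-tetramethyloctadeca-3,5,7,9,11,13,15-heptaen-17-yn-1-ylidene]-3,5,5-trimethylcyclohex-2-en-1-one | CC1=CC(=O)CC(C)(C)/C1=C/C(O)/C(C)=C/C=C/C(C)=C/C=C/C=C(C)/C=C/C=C(\C)C#CC1=C(C)C[C@@H](O)CC1(C)C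
F8 | step 13 | (2E)-4-(diethoxyphosphoryl)-2-methylbut-2-enoic acid | OC(=O)/C(C)=C/CP(=O)(OCC)OCC
F9 | step 13 | S-(4-methylphenyl) (2E)-4-(diethoxyphosphoryl)-2-methylbut-2-enethioate | Cc1ccc(cc1)SC(=O)/C(C)=C/CP(=O)(OCC)OCC
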